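Numbering: ring A = C1(H), C2–C4 (OMe), C4a, C9a; ring B = C4a, spiro C5, C6H2, C7, C8, C9, C9a; ring C = C5, C2'H, C3'(OMe), C4'(=O), C5'(OMe), C6'H.
Cuts, in retrosynthetic order: C2'=C3' and C5'=C6' (ring C falls back to a C5 dialdehyde plus 1,3-dimethoxyacetone). The C7 methyl is then read as a hydrogenated exocyclic methylene, C8–C9 is cut (ring B opens), and last C5–C6 and C4a–C5.
Enabling feature: the C9 carbinol is the neighbour of the C8 methine, the C7 methyl can have been =CH2, and spiro C5 is no stereocentre because ring C is symmetric. Ring B can therefore be closed from an achiral ortho-formylaryl malonate that carries a (Z)-2-methylbut-2-enyl chain.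
Forward: ring A is bought; C4a–C5 comes from malonate arylation, C5–C6 from allylation, ring B from the carbonyl-ene closure, and ring C last from a double aldol addition and elimination.
Stereochemistry: the chiral acid chooses the aldehyde face (C9), the (Z)-alkene relays this to C8 (trans), and hydrogen-atom-transfer hydrogenation relays C8 to C7 (trans).
C5 keeps two methyl esters through the acid step, because a diol acetal there could exchange with the ortho aldehyde into a bridged 2.2.2 bicyclic acetal.

Key step: step 7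

Assumption: the sense of induction of the confined acid cannot be derived from precedent for this ring size. The (S,S) antipode is written, and its mirror image is taken if a trial run shows attack on the Si face of C9 instead of the Re face.

Step 1
Reactants: 1 2-bromo-3,4,5-trimethoxybenzaldehyde
Product: 2 2-(2-bromo-3,4,5-trimethoxyphenyl)-1,3-dioxolane
Conditions: HOCH2CH2OH, p-TsOH·H2O (cat.), toluene, Dean–Stark, reflux
Reagents that add atoms: ethylene glycol, OCCO
Why: Acid-catalysed acetalisation driven by azeotropic removal of water; the free aldehyde would undergo Knoevenagel condensation with the malonate under the basic conditions of step 2.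

Step 2
Reactants: 2 2-(2-bromo-3,4,5-trimethoxyphenyl)-1,3-dioxolane; 3 dimethyl malonate
Product: 4 dimethyl 2-[6-(1,3-dioxolan-2-yl)-2,3,4-trimethoxyphenyl]malonate
Conditions: Pd2(dba)3 (2 mol%), P(t-Bu)3·HBF4 (8 mol%), K3PO4, toluene, 90 °C
Reagents that add atoms: none
Why: Palladium-catalysed α-arylation of a malonate enolate forms C4a–C5; bulky, electron-rich P(t-Bu)3 is the ligand type proven for electron-rich aryl bromides with two ortho substituents, and the acidic monoaryl product rests as its enolate, which stops a second arylation.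

Step 3
Reactants: 5 angelic acid
Product: 6 (Z)-2-methylbut-2-en-1-ol
Conditions: LiAlH4, Et2O, 0 °C to rt
Reagents that add atoms: none
Why: Hydride reduction of the carboxylic acid (as its carboxylate, hence 1,2-selective) leaves the trisubstituted alkene and its (Z) geometry untouched.

Step 4
Reactants: 6 (Z)-2-methylbut-2-en-1-ol
Product: 7 (Z)-1-bromo-2-methylbut-2-ene
Conditions: PBr3 (0.4 equiv), Et2O, −10 °C
Reagents that add atoms: phosphorus tribromide, BrP(Br)Br
Why: SN2 bromination of the primary allylic alcohol through its phosphite ester; low temperature and short contact hold back allylic transposition and Z to E drift, and the volatile bromide is used as an ethereal solution.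

Step 5
Reactants: 4 dimethyl 2-[6-(1,3-dioxolan-2-yl)-2,3,4-trimethoxyphenyl]malonate; 7 (Z)-1-bromo-2-methylbut-2-ene
Product: 8 dimethyl 2-[6-(1,3-dioxolan-2-yl)-2,3,4-trimethoxyphenyl]-2-[(Z)-2-methylbut-2-enyl]malonate
Conditions: NaH, DMF, 0 °C to rt
Reagents that add atoms: none
Why: Malonic ester alkylation forms C5–C6 and the quaternary C5; the crowded enolate attacks the unhindered CH2 terminus of the allylic bromide in SN2 fashion, so the (Z) geometry is carried over.

Step 6
Reactants: 8 dimethyl 2-[6-(1,3-dioxolan-2-yl)-2,3,4-trimethoxyphenyl]-2-[(Z)-2-methylbut-2-enyl]malonate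
Product: 9 dimethyl 2-(6-formyl-2,3,4-trimethoxyphenyl)-2-[(Z)-2-methylbut-2-enyl]malonate (achiral ene precursor)
Conditions: 1 M aq. HCl, THF, rt
Reagents that add atoms: water, O
Why: Acid-catalysed acetal hydrolysis; the donor-substituted benzylic dioxolane opens under conditions too mild to hydrolyse the methyl esters or to protonate the trisubstituted alkene.

Step 7
Reactants: 9 dimethyl 2-(6-formyl-2,3,4-trimethoxyphenyl)-2-[(Z)-2-methylbut-2-enyl]malonate
Product: 10 dimethyl (8S,9R)-9-hydroxy-2,3,4-trimethoxy-8-methyl-7-methylidene-6,7,8,9-tetrahydro-5H-benzo[7]annulene-5,5-dicarboxylate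
Conditions: (S,S)-IDPi (BINOL-derived imidodiphosphorimidate, N-triflyl core, 3,3'-aryl = 3,5-(CF3)2C6H3, 5 mol%), 5 Å MS, CHCl3/methylcyclohexane, 0.02 M, −40 °C
Reagents that add atoms: none
Why: Proposed new method: the confined acid binds the C9 carbonyl oxygen, C8 of the alkene bonds to C9 and one hydrogen of the C7 methyl passes to the oxygen in a single, asynchronous pericyclic event over C9, C8, C7, the methyl carbon, H and O, so that no free C7 cation is left for a neighbouring ester to capture. The closest known reactions are the racemic Me2AlCl-promoted type 2 carbonyl-ene cyclisation to 3-methylenecycloheptanols and the chiral imidodiphosphate and IDPi catalysed carbonyl-ene and Prins-type cyclisations, which so far close five- and six-membered rings, while IDPi acids are known to activate benzaldehydes towards unactivated olefins. Ring B closes in the type 2 mode, a 7-(2,4) closure with the tether on the central ene carbon C7, which forces the new alkene to be exocyclic. C9 is set by the chiral anion pocket, which leaves only the Re face of the bound aldehyde of the achiral substrate open; C8 is set relative to C9 by the (Z)-alkene, because the tether keeps C9a on the C6 side while the oxygen has to lie over the transferring methyl, and this places the C8 methyl anti to the C9–O bond, that is trans on ring B. The step needs ene over Prins or lactonisation chemoselectivity, methyl over C6–H regioselectivity and aldehyde face selectivity; the non-enolisable aldehyde, the acid-stable gem-diester (Thorpe–Ingold folding, no internal acetal possible) and the six-centre geometry, in which only the methyl hydrogens reach the oxygen, secure the first two, and the catalyst secures the third.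

Step 8
Reactants: 10 dimethyl (8S,9R)-9-hydroxy-2,3,4-trimethoxy-8-methyl-7-methylidene-6,7,8,9-tetrahydro-5H-benzo[7]annulene-5,5-dicarboxylate
Product: 11 dimethyl (8S,9R)-9-(tert-butyldimethylsilyloxy)-2,3,4-trimethoxy-8-methyl-7-methylidene-6,7,8,9-tetrahydro-5H-benzo[7]annulene-5,5-dicarboxylate
Conditions: TBSOTf, 2,6-lutidine, CH2Cl2, 0 °C
Reagents that add atoms: tert-butyldimethylsilyl triflate, CC(C)(C)[Si](C)(C)OS(=O)(=O)C(F)(F)F
Why: Silyl ether formation with the reactive triflate covers the hindered benzylic alcohol before it can lactonise onto a C5 ester and shields it from the hydride, oxidant and boron reagents to come.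

Step 9
Reactants: 11 dimethyl (8S,9R)-9-(tert-butyldimethylsilyloxy)-2,3,4-trimethoxy-8-methyl-7-methylidene-6,7,8,9-tetrahydro-5H-benzo[7]annulene-5,5-dicarboxylate
Product: 12 dimethyl (7R,8S,9R)-9-(tert-butyldimethylsilyloxy)-2,3,4-trimethoxy-7,8-dimethyl-6,7,8,9-tetrahydro-5H-benzo[7]annulene-5,5-dicarboxylate
Conditions: Mn(dpm)3 (10 mol%), PhSiH3, t-BuOOH, i-PrOH, rt
Reagents that add atoms: none
Why: Metal-hydride hydrogen-atom-transfer hydrogenation (H atom to the CH2 terminus, then a second H to the tertiary C7 radical) follows product stability and should place the C7 methyl pseudo-equatorial, away from the pseudo-axial C5 ester and trans to the C8 methyl (7R), whereas surface or hydroxyl-directed hydrogenation would deliver hydrogen anti to the C8 methyl and give the cis isomer.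

Step 10
Reactants: 12 dimethyl (7R,8S,9R)-9-(tert-butyldimethylsilyloxy)-2,3,4-trimethoxy-7,8-dimethyl-6,7,8,9-tetrahydro-5H-benzo[7]annulene-5,5-dicarboxylate
Product: 13 [(7R,8S,9R)-9-(tert-butyldimethylsilyloxy)-2,3,4-trimethoxy-7,8-dimethyl-6,7,8,9-tetrahydro-5H-benzo[7]annulene-5,5-diyl]dimethanol
Conditions: LiAlH4, THF, 0 °C to 40 °C
Reagents that add atoms: none
Why: Exhaustive LiAlH4 reduction of a 2,2-disubstituted malonate to the 1,3-diol, a standard transformation that the silyl ether and the aryl ethers tolerate.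

Step 11
Reactants: 13 [(7R,8S,9R)-9-(tert-butyldimethylsilyloxy)-2,3,4-trimethoxy-7,8-dimethyl-6,7,8,9-tetrahydro-5H-benzo[7]annulene-5,5-diyl]dimethanol
Product: 14 (7R,8S,9R)-9-(tert-butyldimethylsilyloxy)-2,3,4-trimethoxy-7,8-dimethyl-6,7,8,9-tetrahydro-5H-benzo[7]annulene-5,5-dicarbaldehyde
Conditions: Dess–Martin periodinane, CH2Cl2, 0 °C to rt
Reagents that add atoms: none
Why: Dess–Martin oxidation of both neopentyl alcohols under base-free conditions, so that the intermediate β-hydroxy aldehyde cannot lose formaldehyde by retro-aldol cleavage and the non-enolisable dialdehyde is not deformylated.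

Step 12
Reactants: 14 (7R,8S,9R)-9-(tert-butyldimethylsilyloxy)-2,3,4-trimethoxy-7,8-dimethyl-6,7,8,9-tetrahydro-5H-benzo[7]annulene-5,5-dicarbaldehyde; 15 1,3-dimethoxyacetone
Product: 18 (7R,8S,9R)-9-(tert-butyldimethylsilyloxy)-2',6'-dihydroxy-2,3,4,3',5'-pentamethoxy-7,8-dimethyl-6,7,8,9-tetrahydrospiro[benzo[7]annulene-5,1'-cyclohexan]-4'-one (ring C diastereomers), via dibutylboron enolate 16 (not isolated), via monoaldol boron aldolate 17 (not isolated)
Conditions: 15 (1.0 equiv), n-Bu2BOTf (1.1 equiv), i-Pr2NEt (1.3 equiv), CH2Cl2, −78 °C; add 14; then n-Bu2BOTf (1.2 equiv), i-Pr2NEt (1.5 equiv), −78 to 0 °C; MeOH, pH 7 buffer, 30% H2O2, 0 °C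
Reagents that add atoms: none
Why: Two boron-mediated aldol additions, the first intermolecular and the second a six-membered ring closure after enolisation of the free methoxymethyl side; covalent boron aldolates do not revert, which shuts off the retro-aldol and deformylation paths open to a 2,2-disubstituted malonaldehyde under alkoxide conditions, and the new ring C centres need no control because step 14 erases them.

Step 13
Reactants: 18 (7R,8S,9R)-9-(tert-butyldimethylsilyloxy)-2',6'-dihydroxy-2,3,4,3',5'-pentamethoxy-7,8-dimethyl-6,7,8,9-tetrahydrospiro[benzo[7]annulene-5,1'-cyclohexan]-4'-one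
Product: 19 (7R,8S,9R)-9,2',6'-trihydroxy-2,3,4,3',5'-pentamethoxy-7,8-dimethyl-6,7,8,9-tetrahydrospiro[benzo[7]annulene-5,1'-cyclohexan]-4'-one
Conditions: HF·pyridine, THF/pyridine, 0 °C to rt
Reagents that add atoms: none
Why: Fluoride-induced desilylation under mildly acidic conditions, chosen because basic fluoride could start a retro-aldol opening of ring C.

Step 14
Reactants: 19 (7R,8S,9R)-9,2',6'-trihydroxy-2,3,4,3',5'-pentamethoxy-7,8-dimethyl-6,7,8,9-tetrahydrospiro[benzo[7]annulene-5,1'-cyclohexan]-4'-one
Product: 21 (7R,8S,9R)-2,3,4,3',5'-pentamethoxy-7,8-dimethyl-4'-oxo-6,7,8,9-tetrahydrospiro[benzo[7]annulene-5,1'-cyclohexa-2',5'-dien]-9-yl acetate (target), via triacetate 20 (not isolated)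
Conditions: Ac2O, Et3N, DMAP (cat.), CH2Cl2, rt; then DBU, rt
Reagents that add atoms: acetic anhydride, CC(=O)OC(C)=O
Why: DMAP-catalysed acetylation of all three hydroxyl groups followed by E1cB elimination; only the two acetates β to the C4' ketone can leave, so the C9 acetate stays, ring C becomes the symmetric dimethoxy dienone and C5 ceases to be stereogenic.

Compound list
1 | 2-bromo-3,4,5-trimethoxybenzaldehyde | COc1cc(C=O)c(Br)c(OC)c1OC | starting material
2 | 2-(2-bromo-3,4,5-trimethoxyphenyl)-1,3-dioxolane | COc1cc(C2OCCO2)c(Br)c(OC)c1OC | intermediate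
3 | dimethyl malonate | COC(=O)CC(=O)OC | starting material
4 | dimethyl 2-[6-(1,3-dioxolan-2-yl)-2,3,4-trimethoxyphenyl]malonate | COC(=O)C(C(=O)OC)c1c(OC)c(OC)c(OC)cc1C1OCCO1 | intermediate
5 | angelic acid, (Z)-2-methylbut-2-enoic acid | C/C=C(/C)C(=O)O | starting material
6 | (Z)-2-methylbut-2-en-1-ol | C/C=C(/C)CO | intermediate
7 | (Z)-1-bromo-2-methylbut-2-ene | C/C=C(/C)CBr | intermediate
8 | dimethyl 2-[6-(1,3-dioxolan-2-yl)-2,3,4-trimethoxyphenyl]-2-[(Z)-2-methylbut-2-enyl]malonate | COC(=O)C(C/C(C)=C\C)(C(=O)OC)c1c(OC)c(OC)c(OC)cc1C1OCCO1 | intermediate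
9 | dimethyl 2-(6-formyl-2,3,4-trimethoxyphenyl)-2-[(Z)-2-methylbut-2-enyl]malonate | COC(=O)C(C/C(C)=C\C)(C(=O)OC)c1c(OC)c(OC)c(OC)cc1C=O | intermediate
10 | dimethyl (8S,9R)-9-hydroxy-2,3,4-trimethoxy-8-methyl-7-methylidene-6,7,8,9-tetrahydro-5H-benzo[7]annulene-5,5-dicarboxylate | COC(=O)C1(C(=O)OC)CC(=C)[C@H](C)[C@@H](O)c2cc(OC)c(OC)c(OC)c21 | intermediate
11 | tert-butyldimethylsilyl ether of 10 | COC(=O)C1(C(=O)OC)CC(=C)[C@H](C)[C@@H](O[Si](C)(C)C(C)(C)C)c2cc(OC)c(OC)c(OC)c21 | intermediate
12 | dimethyl (7R,8S,9R)-9-(tert-butyldimethylsilyloxy)-2,3,4-trimethoxy-7,8-dimethyl-6,7,8,9-tetrahydro-5H-benzo[7]annulene-5,5-dicarboxylate | COC(=O)C1(C(=O)OC)C[C@@H](C)[C@H](C)[C@@H](O[Si](C)(C)C(C)(C)C)c2cc(OC)c(OC)c(OC)c21 | intermediate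
13 | (7R,8S,9R)-5,5-bis(hydroxymethyl) compound (diol) | OCC1(CO)C[C@@H](C)[C@H](C)[C@@H](O[Si](C)(C)C(C)(C)C)c2cc(OC)c(OC)c(OC)c21 | intermediate
14 | (7R,8S,9R)-5,5-dicarbaldehyde | O=CC1(C=O)C[C@@H](C)[C@H](C)[C@@H](O[Si](C)(C)C(C)(C)C)c2cc(OC)c(OC)c(OC)c21 | intermediate
15 | 1,3-dimethoxyacetone | COCC(=O)COC | starting material
16 | dibutylboron enolate of 15 (alkene geometry of no consequence) | COCC(OB(CCCC)CCCC)=COC | intermediate (not isolated)
17 | monoaldol boron aldolate (C5 and side-chain centres of no consequence) | COCC(=O)C(OC)C(OB(CCCC)CCCC)C1(C=O)C[C@@H](C)[C@H](C)[C@@H](O[Si](C)(C)C(C)(C)C)c2cc(OC)c(OC)c(OC)c21 | intermediate (not isolated)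
18 | spiro 2',6'-dihydroxy-3',5'-dimethoxycyclohexan-4'-one, C9 silyl ether (ring C diastereomers) | COC1C(O)C2(C(O)C(OC)C1=O)C[C@@H](C)[C@H](C)[C@@H](O[Si](C)(C)C(C)(C)C)c1cc(OC)c(OC)c(OC)c12 | intermediate
19 | 9,2',6'-triol (ring C diastereomers) | COC1C(O)C2(C(O)C(OC)C1=O)C[C@@H](C)[C@H](C)[C@@H](O)c1cc(OC)c(OC)c(OC)c12 | intermediate
20 | 9,2',6'-triacetate | COC1C(OC(C)=O)C2(C(OC(C)=O)C(OC)C1=O)C[C@@H](C)[C@H](C)[C@@H](OC(C)=O)c1cc(OC)c(OC)c(OC)c12 | intermediate (not isolated)
21 | (7R,8S,9R)-2,3,4,3',5'-pentamethoxy-7,8-dimethyl-4'-oxo-6,7,8,9-tetrahydrospiro[benzo[7]annulene-5,1'-cyclohexa-2',5'-dien]-9-yl acetate | COC1=CC2(C=C(OC)C1=O)C[C@@H](C)[C@H](C)[C@@H](OC(C)=O)c1cc(OC)c(OC)c(OC)c12 | target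

Total step count: 14. Longest linear sequence: 12 steps (1, 2, 5 to 14) from 1; steps 3 and 4 form the side branch.

Steps most likely to fail

Step 7.
- What may go wrong: the donor-rich aldehyde may be activated too weakly. The acid may instead protonate the trisubstituted alkene, which would scramble the Z geometry or let an ester capture the C7 cation. The pocket may tell the two aldehyde faces apart poorly, or the benzylic alcohol may ionise once formed.
- Fallback (known chemistry, from 9 back to 10): Me2AlCl (2.5 equiv), CH2Cl2, −78 to 0 °C carries out the racemic type 2 carbonyl-ene closure. The same (Z)-alkene relay to the trans relation applies, so this gives 10 together with its mirror image, the (8R,9S)-alcohol F1.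
- An acylative kinetic resolution follows: chiral isothiourea benzotetramisole (the antipode that acylates F1 faster), isobutyric anhydride, i-Pr2NEt, CHCl3, 0 °C. It converts F1 into the isobutyrate F2. Unreacted 10 is separated by chromatography and enters step 8.

Step 12.
- What may go wrong: the sequence may stall after the first aldol addition. The second enolisation may go to the wrong side, followed by loss of the boron oxide to an acyclic enone of the wrong geometry. Two ketone molecules may add, or a formyl group may be lost at the crowded C5.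
- Fallback (from 14 back to 21): one of the two ring bonds is made by olefination instead of a second aldol. Diethyl (methoxymethyl)phosphonate is lithiated (LDA, THF, −78 °C) and acylated with methyl methoxyacetate to give diethyl (1,3-dimethoxy-2-oxopropyl)phosphonate F3.
- The dianion of F3 (NaH, then n-BuLi, THF, −78 °C) adds through its terminal CH(OMe) carbon to one formyl group of 14. On warming, the remaining phosphonate carbanion closes ring C on the second formyl group by an intramolecular Horner–Wadsworth–Emmons reaction. The six-membered ring enforces the cis alkene, and the product is the hydroxy enone F4.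
- HF·pyridine gives the diol F5. Ac2O, Et3N, DMAP and then DBU lead through the diacetate F6 to 21.

Step 9.
- What may go wrong: hydrogen delivery to the planar C7 radical may show poor facial selectivity, because ring B may populate a conformer in which the C8 methyl and the C9 silyloxy group are pseudo-axial.
- Fallback (from 11 back to 13): radical hydrogenation is replaced by a true equilibration at C7. 9-BBN, THF, then NaBO3·4H2O gives the primary alcohol F7 as C7 epimers.
- Dess–Martin periodinane followed by DBU in CH2Cl2 equilibrates the C7 carbaldehyde to the isomer with the formyl group pseudo-equatorial and trans to the C8 methyl, the aldehyde F8.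
- NaBH4, MeOH gives the alcohol F9, and MsCl, Et3N gives the mesylate F10.
- LiAlH4, THF, reflux removes the mesylate and reduces both esters in one operation, which gives 13.

Further compounds
F1 | step 7 | dimethyl (8R,9S)-9-hydroxy-2,3,4-trimethoxy-8-methyl-7-methylidene-6,7,8,9-tetrahydro-5H-benzo[7]annulene-5,5-dicarboxylate | COC(=O)C1(C(=O)OC)CC(=C)[C@@H](C)[C@H](O)c2cc(OC)c(OC)c(OC)c21
F2 | step 7 | isobutyrate of F1 | COC(=O)C1(C(=O)OC)CC(=C)[C@@H](C)[C@H](OC(=O)C(C)C)c2cc(OC)c(OC)c(OC)c21
F3 | step 12 | diethyl (1,3-dimethoxy-2-oxopropyl)phosphonate | CCOP(=O)(OCC)C(OC)C(=O)COC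
F4 | step 12 | spiro 6'-hydroxy-3',5'-dimethoxycyclohex-2'-en-4'-one, C9 silyl ether (ring C diastereomers) | COC1=CC2(C(O)C(OC)C1=O)C[C@@H](C)[C@H](C)[C@@H](O[Si](C)(C)C(C)(C)C)c1cc(OC)c(OC)c(OC)c12
F5 | step 12 | 9,6'-diol from F4 | COC1=CC2(C(O)C(OC)C1=O)C[C@@H](C)[C@H](C)[C@@H](O)c1cc(OC)c(OC)c(OC)c12
F6 | step 12 | 9,6'-diacetate from F5 | COC1=CC2(C(OC(C)=O)C(OC)C1=O)C[C@@H](C)[C@H](C)[C@@H](OC(C)=O)c1cc(OC)c(OC)c(OC)c12
F7 | step 9 | dimethyl (8S,9R)-9-(tert-butyldimethylsilyloxy)-7-(hydroxymethyl)-2,3,4-trimethoxy-8-methyl-6,7,8,9-tetrahydro-5H-benzo[7]annulene-5,5-dicarboxylate (C7 epimers) | COC(=O)C1(C(=O)OC)CC(CO)[C@H](C)[C@@H](O[Si](C)(C)C(C)(C)C)c2cc(OC)c(OC)c(OC)c21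
F8 | step 9 | (7R,8S,9R)-7-formyl compound | COC(=O)C1(C(=O)OC)C[C@@H](C=O)[C@H](C)[C@@H](O[Si](C)(C)C(C)(C)C)c2cc(OC)c(OC)c(OC)c21
F9 | step 9 | (7R,8S,9R)-7-(hydroxymethyl) compound | COC(=O)C1(C(=O)OC)C[C@@H](CO)[C@H](C)[C@@H](O[Si](C)(C)C(C)(C)C)c2cc(OC)c(OC)c(OC)c21
F10 | step 9 | (7R,8S,9R)-7-(mesyloxymethyl) compound | COC(=O)C1(C(=O)OC)C[C@@H](COS(C)(=O)=O)[C@H](C)[C@@H](O[Si](C)(C)C(C)(C)C)c2cc(OC)c(OC)c(OC)c21
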